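**Retrosynthetic overview**

1. The C4–prenyl bond is made last. The target is cut back to the fully aromatic methylene-bridged dimer; a catalyst-controlled dearomative prenylation (the prenyl-transferase event of the presumed biosynthesis) turns that arene into the cyclohexadienone ring A and sets the only stereocentre.
2. Methylene bridge: the o-quinone methide of aspidinol (ring B) is captured by methylphlorbutyrophenone (the future ring A), as in the biosynthetic methylene coupling of two acylphloroglucinols.
3. Both halves come from one polyketide-type monomer, methylphlorbutyrophenone: ring B by para-O-methylation, the monomer itself by C-butanoylation of 2-methylphloroglucinol.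
4. Ring order: both six-membered carbocycles are bought as the phloroglucinol nucleus that the polyketide pathway delivers; ring B is finished first, and the dienone ring A is generated last.

Assumption: the target is taken in the tautomer of the given SMILES, in which the quaternary carbon is R; the ligand enantiomer in step 4 is chosen to give this sense of induction, which is checked by the ECD curve of the product.

**Route**

Step 1
Reactants: 1 2-methylphloroglucinol (2-methylbenzene-1,3,5-triol)
Product: 2 methylphlorbutyrophenone, 1-(2,4,6-trihydroxy-3-methylphenyl)butan-1-one
Conditions: butanoic acid (1.1 equiv), BF3·OEt2 (as solvent), 80 °C, 2 h; then H2O/NaOAc, rt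
Reagents that add atoms: butanoic acid, CCCC(=O)O
Why: Friedel–Crafts C-acylation of the electron-rich triol at one of its two equivalent free ring positions gives a single regioisomer, and the hydrogen-bonded (transiently BF2-chelated) aryl ketone is deactivated toward a second acylation.

Step 2
Reactants: 2 methylphlorbutyrophenone
Product: 3 aspidinol, 1-(2,6-dihydroxy-4-methoxy-3-methylphenyl)butan-1-one
Conditions: Me2SO4 (1.0 equiv), K2CO3 (1.0 equiv), acetone, 0 °C → rt, 12 h
Reagents that add atoms: dimethyl sulfate, COS(=O)(=O)OC
Why: Williamson-type O-methylation with one equivalent of base is selective for the 4-OH para to the ketone, which is the most acidic hydroxyl (vinylogous acid) and the only one not hydrogen-bonded to the carbonyl, while the hard sulfate electrophile favours O- over C-methylation.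

Step 3
Reactants: 3 aspidinol; 2 methylphlorbutyrophenone
Product: 6 aromatic methylene-bridged dimer 1-[3-[(3-butanoyl-2,4,6-trihydroxy-5-methylphenyl)methyl]-2,6-dihydroxy-4-methoxy-5-methylphenyl]butan-1-one, via Mannich base 4 (not isolated), via o-quinone methide 5 (not isolated)
Conditions: [CH2=NMe2]I (Eschenmoser's salt, 1.05 equiv), K2CO3 (1.0 equiv), MeCN, 0 °C → rt, 2 h; then 2 (1.3 equiv), 80 °C, 6 h
Reagents that add atoms: N,N-dimethylmethyleneiminium iodide, C=[N+](C)C.[I-]
Why: Mannich aminomethylation can only occur at the single free ring position of 3, and on heating the Mannich base loses Me2NH to an o-quinone methide that is captured in a Michael-type Friedel–Crafts addition by the only free ring carbon of the more nucleophilic triol 2, so the unsymmetrical bridge forms without free formaldehyde that would give homodimers.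

Step 4
Reactants: 6 aromatic methylene-bridged dimer
Product: 7 target, (4R)-2-butanoyl-6-[(3-butanoyl-2,4-dihydroxy-6-methoxy-5-methylphenyl)methyl]-3,5-dihydroxy-4-methyl-4-(3-methylbut-2-en-1-yl)cyclohexa-2,5-dien-1-one
Conditions: prenyl acetate (1.05 equiv), Pd2(dba)3·CHCl3 (2.5 mol %), DACH-phenyl Trost ligand (7.5 mol %, antipode giving (4R)-7), Et3N (1.05 equiv), degassed CH2Cl2, 0 °C → rt; then cold 0.5 M HCl
Reagents that add atoms: prenyl acetate (3-methylbut-2-en-1-yl acetate), CC(=O)OCC=C(C)C
Why: Proposed new method: one equivalent of Et3N ionizes only the most acidic hydroxyl of 6 (the ring A OH para to the ketone), the chiral zerovalent palladium catalyst ionizes prenyl acetate to a π-prenyl complex whose unsubstituted terminus is attacked by the methyl-bearing ortho carbon (less hindered than the benzyl-bearing one, while O-prenyl ethers re-ionize and funnel back), and the ligand pocket distinguishes the two faces of that carbon, which has the phenoxide oxygen on one side and the chelated C–OH on the other, so the quaternary stereocentre is set as R under catalyst control and ring A is dearomatized; the closest known reaction type is the palladium-catalysed asymmetric allylic alkylation (Tsuji–Trost) as used for intermolecular dearomatization of ortho-substituted naphthols and phenols and for linear-selective enantioselective prenylation of carbon nucleophiles.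

**Compound list**

1 | 2-methylphloroglucinol (2-methylbenzene-1,3,5-triol) | Cc1c(O)cc(O)cc1O | starting material
2 | methylphlorbutyrophenone, 1-(2,4,6-trihydroxy-3-methylphenyl)butan-1-one | CCCC(=O)c1c(O)cc(O)c(C)c1O | intermediate
3 | aspidinol, 1-(2,6-dihydroxy-4-methoxy-3-methylphenyl)butan-1-one | CCCC(=O)c1c(O)cc(OC)c(C)c1O | intermediate
4 | Mannich base, 1-[3-[(dimethylamino)methyl]-2,6-dihydroxy-4-methoxy-5-methylphenyl]butan-1-one | CCCC(=O)c1c(O)c(C)c(OC)c(CN(C)C)c1O | intermediate
5 | o-quinone methide, 2-butanoyl-3-hydroxy-5-methoxy-4-methyl-6-methylidenecyclohexa-2,4-dien-1-one | CCCC(=O)C1=C(O)C(C)=C(OC)C(=C)C1=O | intermediate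
6 | aromatic methylene-bridged dimer, 1-[3-[(3-butanoyl-2,4,6-trihydroxy-5-methylphenyl)methyl]-2,6-dihydroxy-4-methoxy-5-methylphenyl]butan-1-one | CCCC(=O)c1c(O)c(C)c(O)c(Cc2c(O)c(C(=O)CCC)c(O)c(C)c2OC)c1O | intermediate
7 | (4R)-2-butanoyl-6-[(3-butanoyl-2,4-dihydroxy-6-methoxy-5-methylphenyl)methyl]-3,5-dihydroxy-4-methyl-4-(3-methylbut-2-en-1-yl)cyclohexa-2,5-dien-1-one (CNP0219644.1) | CCCC(=O)C1=C(O)[C@](C)(CC=C(C)C)C(O)=C(Cc2c(O)c(C(=O)CCC)c(O)c(C)c2OC)C1=O | target

**Step count and risks**

Total step count: 4. Longest linear sequence: 4 steps (1 → 2 → 3 → 6 → 7; compound 2 is also used a second time as the coupling partner in step 3).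

Steps most likely to fail:

Step 4 (enantioselective, site-selective dearomative prenylation of the unprotected dimer). The risks are low ee, attack at the benzyl-bearing carbon or on ring B, and double prenylation. The fallback sets out from 6 and comes back at 7, and replaces catalyst control by resolution. Compound 6 is C-prenylated without any chiral agent under the classical lupulone-type conditions (prenyl bromide, aqueous KOH, 0 °C). This gives the racemate, that is 7 together with the (4S)-enantiomer of the target F1. The two are separated by preparative supercritical-fluid chromatography on an amylose tris(3,5-dimethylphenylcarbamate) phase and assigned by ECD; 7 is kept.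

Step 3 (unsymmetrical methylene bridge). The risks are sluggish loss of Me2NH and methylene scrambling to the two homodimers. The fallback sets out from 2 and comes back at 6, and avoids any cross-coupling. Compound 2 is condensed with formaldehyde (0.5 equiv, aqueous, catalytic acid, rt) to the symmetrical dimer bis(3-butanoyl-2,4,6-trihydroxy-5-methylphenyl)methane F2, where no cross-selectivity question exists. F2 is then desymmetrized by statistical mono-O-methylation of one of its two equivalent para-hydroxyls (Me2SO4 0.9 equiv, K2CO3, acetone). This gives 6, and unreacted F2 is recycled.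

Step 2 (mono-O-methylation of one of three hydroxyls). The risks are over-methylation and some C-methylation. The fallback sets out from 2 and comes back at 3, and replaces selection by acidity with selection by chelation. Compound 2 is exhaustively O-methylated (excess Me2SO4, K2CO3, acetone, reflux) to 1-(2,4,6-trimethoxy-3-methylphenyl)butan-1-one F3. The two methoxy groups ortho to the ketone are then cleaved with BCl3 (excess, CH2Cl2, 0 °C → rt), which is delivered by coordination to the carbonyl and leaves the para-methoxy group in place, giving 3.

**Further compounds**

F1 | step 4 | (4S)-2-butanoyl-6-[(3-butanoyl-2,4-dihydroxy-6-methoxy-5-methylphenyl)methyl]-3,5-dihydroxy-4-methyl-4-(3-methylbut-2-en-1-yl)cyclohexa-2,5-dien-1-one (enantiomer of 7) | CCCC(=O)C1=C(O)[C@@](C)(CC=C(C)C)C(O)=C(Cc2c(O)c(C(=O)CCC)c(O)c(C)c2OC)C1=O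
F2 | step 3 | bis(3-butanoyl-2,4,6-trihydroxy-5-methylphenyl)methane | CCCC(=O)c1c(O)c(C)c(O)c(Cc2c(O)c(C)c(O)c(C(=O)CCC)c2O)c1O
F3 | step 2 | 1-(2,4,6-trimethoxy-3-methylphenyl)butan-1-one | CCCC(=O)c1c(OC)cc(OC)c(C)c1OC
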